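## Retrosynthetic overview
1. Target ⇐ global desilylation of the hexa-silyl-protected 1,2-dihydronaphthalene **15**. The C3=C4 bond and the new ring are made last, by intramolecular aldol condensation of an ortho-aryl aldehyde onto the aroylmethyl CH2 of 1,4-diketone **14**.
2. **14** ⇐ enantioselective, Brønsted-acid-catalysed Friedel–Crafts conjugate arylation of the 2-arylidene-1,4-diketone **12** with the formyl arene **7**. This forms C1–C8a and sets C1; C2 arises by enol protonation.
3. **12** ⇐ Knoevenagel condensation of the symmetrical 1,4-diketone **4** (from 4-hydroxyacetophenone) with aldehyde **11** (from 2,3,4-trihydroxybenzaldehyde). **7** comes from 5-hydroxyvanillin.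

Abbreviations: TBS = SiMe2tBu; TIPS = Si(iPr)3.

Assumptions:
- The target is 1,2-cis (C1 aryl and C2 aroyl on the same face). I assume this is the thermodynamic isomer, so C2 equilibrates to it in step 8.
- The TRIP enantiomer is chosen to give C1 = S; it is to be found by screening both enantiomers.
- In step 4, the 4-OH and 3-OH silylate preferentially and the chelated 2-OH stays free.

## Route

**Step 1**
Reactants: **1** 4′-hydroxyacetophenone; **2** TBSCl
Product: **3** 4′-(TBSO)acetophenone
Conditions: TBSCl, imidazole, DMF, rt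
Reagents that add atoms: TBSCl, CC(C)(C)[Si](C)(C)Cl
Why: Standard silylation of a phenol. It protects the 4-OH through the enolate and condensation chemistry and is removed in step 9.

**Step 2**
Reactants: **3** 4′-(TBSO)acetophenone (2 equiv; two molecules of **3** couple)
Product: **4** 1,4-bis[4-(TBSO)phenyl]butane-1,4-dione
Conditions: LDA (1.05 equiv per **3**), THF, –78 °C; then CuBr2 (1.1 equiv per **3**), –78 → 0 °C
Reagents that add atoms: none (CuBr2 is the oxidant; 2 × **3** → **4** + 2 H)
Why: Cu(II)-mediated oxidative homocoupling of the lithium enolate (Ito–Saegusa type) joins two α-carbons to give the symmetrical 1,4-diketone. The aryl silyl ethers survive at –78 °C.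

**Step 3**
Reactants: **5** 3,4-dihydroxy-5-methoxybenzaldehyde (5-hydroxyvanillin); **6** TIPSCl
Product: **7** 3-methoxy-4,5-bis(TIPSO)benzaldehyde
Conditions: TIPSCl (2.4 equiv), imidazole, DMF, 50 °C
Reagents that add atoms: TIPSCl, CC(C)[Si](Cl)(C(C)C)C(C)C
Why: Bis-silylation of the catechol. The bulky OTIPS group next to C2 shields that position, so in step 7 attack occurs at the other ortho position, which lies between CHO and OMe and is para to an OTIPS group.

**Step 4**
Reactants: **8** 2,3,4-trihydroxybenzaldehyde; **2** TBSCl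
Product: **9** 3,4-bis(TBSO)-2-hydroxybenzaldehyde
Conditions: TBSCl (2.2 equiv), imidazole, DMF, 0 °C → rt
Reagents that add atoms: TBSCl, CC(C)(C)[Si](C)(C)Cl
Why: The 4-OH and 3-OH silylate. The 2-OH is hydrogen-bonded to the CHO and stays free.

**Step 5**
Reactants: **9**; **10** MeI
Product: **11** 3,4-bis(TBSO)-2-methoxybenzaldehyde
Conditions: MeI, K2CO3, acetone, 40 °C
Reagents that add atoms: MeI, CI
Why: O-Methylation of the chelated phenol installs the 2-OMe of the pendant ring.

**Step 6**
Reactants: **4** (2.5 equiv); **11** (1 equiv)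
Product: **12** (E)-2-[3,4-bis(TBSO)-2-methoxybenzylidene]-1,4-bis[4-(TBSO)phenyl]butane-1,4-dione
Conditions: piperidine (30 mol%), AcOH (30 mol%), PhMe, 4 Å MS, 80 °C
Reagents that add atoms: none (loses H2O)
Why: Amine-catalysed Knoevenagel (Claisen–Schmidt-type) condensation. Excess diketone limits bis-condensation, and the E-enone (aryl trans to the aroyl group) is the thermodynamic isomer.

**Step 7**
Reactants: **12**; **7** (1.5 equiv); **13** TRIP (10 mol%), as the single enantiomer that gives C1 = S
Product: **14** (2R)-2-[(S)-(2-formyl-6-methoxy-4,5-bis(TIPSO)phenyl)(3,4-bis(TBSO)-2-methoxyphenyl)methyl]-1,4-bis[4-(TBSO)phenyl]butane-1,4-dione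
Conditions: **13** (10 mol%), 4 Å MS, PhCF3, 40 °C, 72 h
Reagents that add atoms: none (**13** is a catalyst; **14** = **12** + **7**)
Why: Proposed new method: enantioselective Friedel–Crafts conjugate arylation of a β-aryl-2-acyl enone by an ortho-formyl trialkoxyarene, controlled by a chiral phosphate.
- Mechanism: the phosphoric acid binds the 1,4-diketone by hydrogen bonding and ion pairing. The arene attacks through the C–H between CHO and OMe (para to OTIPS) at the β-carbon of the enone, from the face left open by the 3,3′-triisopropylphenyl groups. This sets C1 (S). The resulting enol is protonated at C2.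
- Closest known reaction: chiral phosphoric acid-catalysed Friedel–Crafts alkylation of electron-rich arenes with enones and β,γ-unsaturated α-ketoesters.
- Side reaction: any indanol from intramolecular aldol of the enol onto the CHO is reversible under the step 8 conditions.
- C2 is not controlled here and converges in step 8.

**Step 8**
Reactants: **14**
Product: **15** hexa-silyl-protected (1S,2S)-1,2-dihydronaphthalene
Conditions: piperidine (30 mol%), AcOH (30 mol%), PhMe, 4 Å MS, 60 °C
Reagents that add atoms: none (loses H2O)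
Why: Intramolecular amine-catalysed aldol condensation.
- Ring closure and regiochemistry: the less hindered aroylmethyl ketone (via its enamine or enol) attacks the aldehyde to close the six-membered ring. Dehydration gives the conjugated C3=C4 enone. The alternative five-membered aldol adduct has a quaternary C2, cannot dehydrate and reverts.
- C2 stereochemistry: C2–H is α to its own aroyl group, so it epimerises and equilibrates to the cis isomer.
- C1 is a non-enolisable benzhydryl centre and is untouched.

**Step 9**
Reactants: **15**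
Product: **16** target (1S,2S)
Conditions: TBAF (12 equiv), AcOH (12 equiv), THF, 0 °C → rt, degassed, dark
Reagents that add atoms: none
Why: AcOH-buffered fluoride cleaves all six aryl silyl ethers (aryl TBS and TIPS ethers are good fluoride acceptors). The aryl methyl ethers, enone and ketones survive, and buffering prevents epimerisation at C2.

## Compound list
1 | 4′-hydroxyacetophenone | CC(=O)c1ccc(O)cc1 | starting material
2 | TBSCl | CC(C)(C)[Si](C)(C)Cl | starting material (reagent)
3 | 4′-(TBSO)acetophenone | CC(=O)c1ccc(O[Si](C)(C)C(C)(C)C)cc1 | intermediate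
4 | 1,4-bis[4-(TBSO)phenyl]butane-1,4-dione | O=C(CCC(=O)c1ccc(O[Si](C)(C)C(C)(C)C)cc1)c1ccc(O[Si](C)(C)C(C)(C)C)cc1 | intermediate
5 | 5-hydroxyvanillin (3,4-dihydroxy-5-methoxybenzaldehyde) | COc1cc(C=O)cc(O)c1O | starting material
6 | TIPSCl | CC(C)[Si](Cl)(C(C)C)C(C)C | starting material (reagent)
7 | 3-methoxy-4,5-bis(TIPSO)benzaldehyde | COc1cc(C=O)cc(O[Si](C(C)C)(C(C)C)C(C)C)c1O[Si](C(C)C)(C(C)C)C(C)C | intermediate
8 | 2,3,4-trihydroxybenzaldehyde | O=Cc1ccc(O)c(O)c1O | starting material
9 | 3,4-bis(TBSO)-2-hydroxybenzaldehyde | O=Cc1ccc(O[Si](C)(C)C(C)(C)C)c(O[Si](C)(C)C(C)(C)C)c1O | intermediate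
10 | iodomethane | CI | starting material (reagent)
11 | 3,4-bis(TBSO)-2-methoxybenzaldehyde | COc1c(C=O)ccc(O[Si](C)(C)C(C)(C)C)c1O[Si](C)(C)C(C)(C)C | intermediate
12 | (E)-arylidene diketone | COc1c(/C=C(/C(=O)c2ccc(O[Si](C)(C)C(C)(C)C)cc2)CC(=O)c2ccc(O[Si](C)(C)C(C)(C)C)cc2)ccc(O[Si](C)(C)C(C)(C)C)c1O[Si](C)(C)C(C)(C)C | intermediate
13 | TRIP chiral phosphoric acid catalyst (axial chirality not encoded in SMILES) | O=P1(O)Oc2c(-c3c(C(C)C)cc(C(C)C)cc3C(C)C)cc3ccccc3c2-c2c(O1)c(-c1c(C(C)C)cc(C(C)C)cc1C(C)C)cc1ccccc21 | starting material (catalyst)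
14 | Friedel–Crafts adduct (diarylmethine S, butanedione C2 R) | COc1c([C@@H](c2c(C=O)cc(O[Si](C(C)C)(C(C)C)C(C)C)c(O[Si](C(C)C)(C(C)C)C(C)C)c2OC)[C@@H](CC(=O)c2ccc(O[Si](C)(C)C(C)(C)C)cc2)C(=O)c2ccc(O[Si](C)(C)C(C)(C)C)cc2)ccc(O[Si](C)(C)C(C)(C)C)c1O[Si](C)(C)C(C)(C)C | intermediate
15 | hexa-silyl-protected derivative of the target | COc1c([C@H]2c3c(cc(O[Si](C(C)C)(C(C)C)C(C)C)c(O[Si](C(C)C)(C(C)C)C(C)C)c3OC)C=C(C(=O)c3ccc(O[Si](C)(C)C(C)(C)C)cc3)[C@H]2C(=O)c2ccc(O[Si](C)(C)C(C)(C)C)cc2)ccc(O[Si](C)(C)C(C)(C)C)c1O[Si](C)(C)C(C)(C)C | intermediate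
16 | target | COc1c([C@H]2c3c(cc(O)c(O)c3OC)C=C(C(=O)c3ccc(O)cc3)[C@H]2C(=O)c2ccc(O)cc2)ccc(O)c1O | target

## Totals
Total steps: 9. Longest linear sequence: 6 (for example 8 → 9 → 11 → 12 → 14 → 15 → 16, steps 4–9; or 1 → 3 → 4 → 12 → 14 → 15 → 16, steps 1, 2, 6–9).

## Three steps most likely to fail
1. **Step 7 (proposed new Friedel–Crafts arylation).** The ortho-formyl arene is only weakly nucleophilic, the attacked position is flanked by CHO and OMe, and the acceptor is a deactivated, donor-substituted enone.
   - Fallback (known chemistry): Rh/chiral-diene Hayashi–Miyaura asymmetric 1,4-addition to **12** of the arylboronic ester corresponding to **7**, made from the acetal-protected 2-bromo arene derived from **7**. The acetal is then unmasked to the aldehyde, giving **14**.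
2. **Step 6 (mono-Knoevenagel).** The ortho-OMe, electron-rich aldehyde is sluggish, and bis-condensation or Z/E mixtures are possible.
   - Fallback: α-brominate **4** (PhNMe3+ Br3–), convert the bromide to the phosphonium salt and ylide, and run a Wittig reaction with **11** to give **12**.
3. **Step 8 (cyclodehydration and C2 configuration).** The indanol pathway may dominate, or C2 may equilibrate to the trans isomer.
   - Fallback: a stepwise sequence. Form the silyl enol ether of the aroylmethyl ketone (TBSOTf, Et3N) and run a TiCl4-mediated intramolecular Mukaiyama aldol. Then dehydrate with Burgess reagent or MsCl/Et3N–DBU, and correct C2 by DBU equilibration if needed.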